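4 questions, and our reckoning goes after one of them: how far the substrate goes before the flask stops.

| flask | substrate | coupling partner | remark | time |
|---|---|---|---|---|
| maple | 0.20 M | 0.75 equiv | run made earlier |  |
| elm | 0.20 M | 3 equiv | run made earlier |  |
| flask | 0.20 M | 1.50 equiv |  | 8.0 min |

| run | time / min | substrate / % | single product / % | other mono adduct / % |
|---|---|---|---|---|
| maple | 0.333 | 95 | 4 | 6 |
| maple | 1.00 | 86 | 4 | 7 |
| maple | 2.00 | 81 | 7 | 6 |
| maple | 3.00 | 83 | 10 | 9 |
| maple | 4.00 | 78 | 9 | 10 |
| maple | 5.00 | 77 | 13 | 11 |
| maple | 6.00 | 78 | 12 | 8 |
| elm | 0.500 | 79 | 11 | 9 |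
| elm | 0.833 | 76 | 12 | 9 |
| elm | 1.33 | 72 | 11 | 10 |
| elm | 2.00 | 69 | 19 | 14 |
| elm | 3.00 | 67 | 18 | 14 |
| elm | 4.00 | 66 | 18 | 14 |
| elm | 6.00 | 65 | 14 | 12 |

(each reading ± 2 percentage points)

- for single product the crystals are counted in
- as a solid, counted per litre of solution: crystals
- the earlier runs were read with a standard deviation of 2 percentage points
- steps that have been proposed: substrate + coupling partner -> single product; substrate + coupling partner -> other mono adduct; coupling partner + single product -> double product; coupling partner + other mono adduct -> double product; 2 coupling partner -> homo dimer; single product <-> isomer of the product; crystals <-> single product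

- substrate at 8.0 min, in percent of the substrate charged
- single product at 8.0 min, in percent of the substrate charged
- other mono adduct at 8.0 min, in percent of the substrate charged
- double product at 8.0 min, in percent of the substrate charged

The decision for this flask is whether to wait or to charge more coupling partner. Waiting looks poor: the elm run's substrate drops by 2 percentage points from 3.00 min to 6.00 min, with readings scattered by 2 points. Charging looks poor too. If the proposed step to homo dimer runs, partner meets itself at a rate going with partner squared, but meets substrate with partner times substrate. The ratio follows partner over substrate, so a larger charge should lose a larger share, and that share should ease as partner falls.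

We take the fraction of substrate consumed at the stall, x, as the mean of the last 3 readings:

x(maple) = 0.223, or 0.298 per equivalent

x(elm) = 0.340, or 0.113 per equivalent

The elm run takes less per equivalent, as that ratio suggests. Hence the cheapest rule, with no rate constants:

n = ln[x(elm)/x(maple)] / ln[charge ratio] = 0.303

This n is the stall exponent, the power of the partner charge to which x rises. For this flask:

x = x(maple) × 1.23 = 0.276, so 72.4 % of the substrate stays.

We keep 1.50 equiv and read at 8.0 min. The forecast differs from our reckoning on substrate; it gives 71 % substrate, 14 % single product, 12 % other mono adduct and 2 % double product: “Once it is gone, everything freezes.”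

The flask gives 69.3 %, 11.6 %, 12.5 % and 1.92 %.

    substrate + coupling partner → single product (k = 0.0176 M⁻¹ s⁻¹)
    substrate + coupling partner → other mono adduct (k = 0.0122 M⁻¹ s⁻¹)
    coupling partner + single product → double product (k = 0.0186 M⁻¹ s⁻¹)
    coupling partner + other mono adduct → double product (k = 5.98 × 10⁻⁴ M⁻¹ s⁻¹)
    2 coupling partner → homo dimer (k = 0.100 M⁻¹ s⁻¹)
    single product ⇌ isomer of the product (K = 1.20, k = 0.00104 s⁻¹)
    crystals ⇌ single product, rate k7*(cs7 - [single product]) while solid is left; crystals form when [single product] > cs7 (solubility = 0.0730 M, k = 0.160 s⁻¹)

Left ten times as long, to 80.0 min, the flask's substrate goes from 69.3 % to 68.2 %, so its x goes from 30.7 %, against our 27.6 %, to 31.8 %. Coupling partner, the limiting reagent despite the excess charged, stands at 0.83 % of its charge at 8.00 min. Left ten times as long, the flask holds 13.0 % other mono adduct and 2.02 % double product, while its single product falls from 11.6 % to 7.64 % and its isomer of the product rises from 4.71 % to 9.16 %.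

In the neighbour flask with 0.900 equiv, n gives x = 0.236, so 76.4 % of the substrate stays. That neighbour flask computes to 74.4 % substrate.

The numbers in the tables were computed on assumed constants, noise included.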